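**Retrosynthetic overview**
1. Target ⇒ (O9 acetylation, C11–C13 β-elimination, O8 acylation with epoxy acid 4) ⇒ ten-membered 8-hydroxy-9-silyloxy dienoate 27.
2. 27 ⇒ C8–C9 bond: the samarium ketyl of a C8 aldehyde adds to C9 of a β-silyloxyacrylate whose C10 carries a C1=C2=C3 allene (25); prototropy then turns the allene into the C1(10),C2 diene.
3. Enabling features: the vicinal C8/C9 oxygens next to the C14 ester on C10 (both carbons are aldehyde carbons in the seco form), and the trans C4–C5 oxirane plus the trans-fused γ-lactone (O, C6, C7, C11, C12), which exclude every ring smaller than the ten-membered carbocycle; the allene keeps spin and charge away from the oxirane.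
4. 25 ⇒ propargyl Claisen rearrangement (C10–C1) of a propiolate-derived vinyl ether on the C3 carbinol; lactone core ⇒ butenolide 15 (vinyl at C7, silyloxymethyl at C11) ⇒ enal 9 + methyl propiolate 10.
5. Ring order: C4–C5 oxirane (step 7), γ-lactone (step 8), ten-membered carbocycle (step 16); the side-chain oxirane is made separately (step 2).

Key step: step 16

Remark: locants C1–C15 are germacrane numbers (C1–C10 ring, C11/C12/C13 lactone α-carbon, carbonyl and exocyclic carbon, C14 ester carbon on C10, C15 methyl on C4).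
Assumption: (S,S)-ProPhenol is taken as the ligand enantiomer that gives the 6R carbinol in step 6; if the facial sense is the opposite, (R,R)-ProPhenol is used.
Remark: the C3 carbinol (20–23), C8 in diol 21, and the allene axis and C10 (24–26) are carried as mixtures that are erased in step 16; these descriptors are left open in the SMILES.

Step 1
Reactants: 1 tiglic acid
Product: 2 (2E)-2-methylbut-2-en-1-ol
Conditions: LiAlH4, Et2O, 0 °C
Reagents that add atoms: none
Why: Hydride reduction of the acid should give the allylic alcohol without touching the trisubstituted E-alkene; no stereocentre is formed.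

Step 2
Reactants: 2 (2E)-2-methylbut-2-en-1-ol
Product: 3 [(2R,3R)-2,3-dimethyloxiran-2-yl]methanol
Conditions: Ti(OiPr)4 (10 mol %), D-(−)-diethyl tartrate (12 mol %), t-BuOOH, 4 Å molecular sieves, CH2Cl2, −20 °C
Reagents that add atoms: tert-butyl hydroperoxide CC(C)(C)OO
Why: Sharpless asymmetric epoxidation of an E-allylic alcohol; the D-(−)-tartrate complex should deliver oxygen to the face that gives the 2R,3R oxirane (mirror image of the 2S,3S product of the L-(+)-tartrate).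

Step 3
Reactants: 3 [(2R,3R)-2,3-dimethyloxiran-2-yl]methanol
Product: 4 (2S,3R)-2,3-dimethyloxirane-2-carboxylic acid
Conditions: RuCl3·xH2O (2 mol %), NaIO4, CCl4–MeCN–H2O, 23 °C
Reagents that add atoms: sodium periodate [Na+].[O-]I(=O)(=O)=O; water O
Why: RuO4 oxidation of a primary epoxy alcohol to the glycidic acid; neither oxirane carbon is touched (C2 is quaternary), so only the CIP descriptor at C2 changes.

Step 4
Reactants: 5 tert-butyldimethyl(prop-2-yn-1-yloxy)silane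
Product: 8 (2E)-4-[(tert-butyldimethylsilyl)oxy]-3-methylbut-2-en-1-ol, via alkenylalane 6 (not isolated), via lithium aluminate 7 (not isolated)
Conditions: Me3Al, Cp2ZrCl2 (20 mol %), CH2Cl2, 0 → 23 °C; then n-BuLi, THF, −78 °C; (CH2O)n, −78 → 23 °C
Reagents that add atoms: trimethylaluminium C[Al](C)C; formaldehyde (from paraformaldehyde) C=O
Why: Negishi zirconium-catalysed carboalumination adds methyl and aluminium syn across the terminal alkyne (methyl to the internal carbon), which fixes the E olefin (C6 cis to C15), and the aluminate is hydroxymethylated with retention.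

Step 5
Reactants: 8 (2E)-4-[(tert-butyldimethylsilyl)oxy]-3-methylbut-2-en-1-ol
Product: 9 (2E)-4-[(tert-butyldimethylsilyl)oxy]-3-methylbut-2-enal
Conditions: MnO2, CH2Cl2, 23 °C
Reagents that add atoms: none
Why: Allylic oxidation with MnO2 should give the enal without E/Z isomerisation.

Step 6
Reactants: 9 (2E)-4-[(tert-butyldimethylsilyl)oxy]-3-methylbut-2-enal; 10 methyl propiolate
Product: 12 methyl (4R,5E)-7-[(tert-butyldimethylsilyl)oxy]-4-hydroxy-6-methylhept-5-en-2-ynoate, via methylzinc alkynylide 11 (not isolated)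
Conditions: Me2Zn, (S,S)-ProPhenol (10 mol %), Ph3P=O (20 mol %), toluene, 4 °C
Reagents that add atoms: none
Why: Zinc–ProPhenol catalysed enantioselective alkynylation of an enal; the dinuclear zinc catalyst differentiates the aldehyde faces and sets C6 (R by CIP at this stage).

Step 7
Reactants: 12 methyl (4R,5E)-7-[(tert-butyldimethylsilyl)oxy]-4-hydroxy-6-methylhept-5-en-2-ynoate
Product: 13 methyl (4S)-4-hydroxy-4-[(2R,3R)-3-{[(tert-butyldimethylsilyl)oxy]methyl}-3-methyloxiran-2-yl]but-2-ynoate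
Conditions: mCPBA, CH2Cl2, 0 °C
Reagents that add atoms: 3-chloroperbenzoic acid OOC(=O)c1cccc(Cl)c1
Why: Hydroxyl-directed peracid epoxidation; A(1,3) strain with the C15 methyl (cis to C6) holds H-6 in the olefin plane, so the hydrogen-bonded peracid should attack syn to the hydroxyl and give the threo 4R,5R oxirane, while the electron-poor ynoate is inert.

Step 8
Reactants: 13 methyl (4S)-4-hydroxy-4-[(2R,3R)-3-{[(tert-butyldimethylsilyl)oxy]methyl}-3-methyloxiran-2-yl]but-2-ynoate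
Product: 15 (5S)-5-[(2R,3R)-3-{[(tert-butyldimethylsilyl)oxy]methyl}-3-methyloxiran-2-yl]furan-2(5H)-one, via Z-hydroxy-enoate 14 (not isolated)
Conditions: H2 (1 atm), Pd/CaCO3–Pb(OAc)2 (Lindlar catalyst), quinoline, EtOAc, 23 °C; then silica gel, CH2Cl2
Reagents that add atoms: none
Why: Lindlar semi-hydrogenation gives the cis-γ-hydroxy enoate, which should lactonise to the butenolide; C6 is not touched.

Step 9
Reactants: 15 (5S)-5-[(2R,3R)-3-{[(tert-butyldimethylsilyl)oxy]methyl}-3-methyloxiran-2-yl]furan-2(5H)-one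
Product: 17 (3R,4S,5S)-5-[(2R,3R)-3-{[(tert-butyldimethylsilyl)oxy]methyl}-3-methyloxiran-2-yl]-4-ethenyl-3-{[(triisopropylsilyl)oxy]methyl}oxolan-2-one, via magnesium enolate 16 (not isolated)
Conditions: CH2=CHMgBr, CuBr·SMe2 (10 mol %), THF, −78 °C; then i-Pr3SiOCH2Cl, DMPU, −78 → −20 °C
Reagents that add atoms: vinylmagnesium bromide C=C[Mg]Br; (triisopropylsilyloxy)methyl chloride ClCO[Si](C(C)C)(C(C)C)C(C)C
Why: Tandem conjugate addition–enolate alkylation of a γ-substituted butenolide; the vinyl group should add anti to the C6 side chain (sets C7) and the chloromethyl ether anti to the vinyl group (sets C11), giving the all-trans lactone with C8 masked as vinyl and C13 as a silyloxymethyl group.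

Step 10
Reactants: 17 (3R,4S,5S)-5-[(2R,3R)-3-{[(tert-butyldimethylsilyl)oxy]methyl}-3-methyloxiran-2-yl]-4-ethenyl-3-{[(triisopropylsilyl)oxy]methyl}oxolan-2-one
Product: 18 (3R,4S,5S)-4-ethenyl-5-[(2R,3R)-3-(hydroxymethyl)-3-methyloxiran-2-yl]-3-{[(triisopropylsilyl)oxy]methyl}oxolan-2-one
Conditions: HF·pyridine, pyridine, THF, 0 °C
Reagents that add atoms: none
Why: Buffered HF·pyridine should cleave the primary tert-butyldimethylsilyl ether faster than the bulkier primary triisopropylsilyl ether, and the oxirane tolerates these conditions.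

Step 11
Reactants: 18 (3R,4S,5S)-4-ethenyl-5-[(2R,3R)-3-(hydroxymethyl)-3-methyloxiran-2-yl]-3-{[(triisopropylsilyl)oxy]methyl}oxolan-2-one
Product: 19 (2S,3R)-3-[(2S,3S,4R)-3-ethenyl-5-oxo-4-{[(triisopropylsilyl)oxy]methyl}oxolan-2-yl]-2-methyloxirane-2-carbaldehyde
Conditions: Dess–Martin periodinane, pyridine, CH2Cl2, 0 → 23 °C
Reagents that add atoms: none
Why: Dess–Martin oxidation of the primary alcohol; the α-carbon C4 is quaternary, so the epoxy aldehyde cannot epimerise.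

Step 12
Reactants: 19 (2S,3R)-3-[(2S,3S,4R)-3-ethenyl-5-oxo-4-{[(triisopropylsilyl)oxy]methyl}oxolan-2-yl]-2-methyloxirane-2-carbaldehyde
Product: 20 (3R,4S,5S)-4-ethenyl-5-[(2R,3R)-3-(1-hydroxyprop-2-yn-1-yl)-3-methyloxiran-2-yl]-3-{[(triisopropylsilyl)oxy]methyl}oxolan-2-one (C3 epimers)
Conditions: HC≡CMgBr, THF, −78 °C
Reagents that add atoms: ethynylmagnesium bromide C#C[Mg]Br
Why: Grignard addition to the highly electrophilic α,β-epoxy aldehyde should outpace attack on the lactone at −78 °C; both C3 epimers are used because C3 becomes sp2 later.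

Step 13
Reactants: 20 (3R,4S,5S)-4-ethenyl-5-[(2R,3R)-3-(1-hydroxyprop-2-yn-1-yl)-3-methyloxiran-2-yl]-3-{[(triisopropylsilyl)oxy]methyl}oxolan-2-one
Product: 22 (2S,3S,4R)-2-[(2R,3R)-3-(1-hydroxyprop-2-yn-1-yl)-3-methyloxiran-2-yl]-5-oxo-4-{[(triisopropylsilyl)oxy]methyl}oxolane-3-carbaldehyde, via vicinal diol 21 (not isolated)
Conditions: OsO4 (2 mol %), NaIO4, 2,6-lutidine, dioxane–H2O, 23 °C
Reagents that add atoms: osmium tetroxide O=[Os](=O)(=O)=O; sodium periodate [Na+].[O-]I(=O)(=O)=O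
Why: Lemieux–Johnson oxidation; only the monosubstituted vinyl group is osmylated and cleaved (alkyne and oxirane are inert), and the all-trans arrangement at C7 is the thermodynamically favoured one.

Step 14
Reactants: 22 (2S,3S,4R)-2-[(2R,3R)-3-(1-hydroxyprop-2-yn-1-yl)-3-methyloxiran-2-yl]-5-oxo-4-{[(triisopropylsilyl)oxy]methyl}oxolane-3-carbaldehyde; 10 methyl propiolate
Product: 23 methyl (2E)-3-({1-[(2R,3R)-3-[(2S,3S,4R)-3-formyl-5-oxo-4-{[(triisopropylsilyl)oxy]methyl}oxolan-2-yl]-2-methyloxiran-2-yl]prop-2-yn-1-yl}oxy)prop-2-enoate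
Conditions: N-methylmorpholine, CH2Cl2, 23 °C
Reagents that add atoms: none
Why: Amine-catalysed oxa-Michael addition of the propargylic alcohol to the propiolate should give the E-β-alkoxyacrylate; the aldehyde is a spectator.

Step 15
Reactants: 23 methyl (2E)-3-({1-[(2R,3R)-3-[(2S,3S,4R)-3-formyl-5-oxo-4-{[(triisopropylsilyl)oxy]methyl}oxolan-2-yl]-2-methyloxiran-2-yl]prop-2-yn-1-yl}oxy)prop-2-enoate
Product: 25 methyl (2Z)-3-[(tert-butyldimethylsilyl)oxy]-2-{3-[(2R,3R)-3-[(2S,3S,4R)-3-formyl-5-oxo-4-{[(triisopropylsilyl)oxy]methyl}oxolan-2-yl]-2-methyloxiran-2-yl]propa-1,2-dien-1-yl}prop-2-enoate, via allenyl aldo-ester 24 (not isolated)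
Conditions: AgSbF6 (5 mol %), CH2Cl2, 23 °C; then TBSOTf, 2,6-lutidine, −78 °C
Reagents that add atoms: tert-butyldimethylsilyl trifluoromethanesulfonate CC(C)(C)[Si](C)(C)OS(=O)(=O)C(F)(F)F
Why: Silver-catalysed propargyl Claisen rearrangement of the electron-poor propargyl vinyl ether builds C10–C1 and the allene, and the acidic chelated enol of the formyl ester is O-silylated at −78 °C before prototropy, which should give the Z enol ether (silyloxy cis to the ester); the C3 centre becomes the allene axis (mixture, erased later).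

Step 16
Reactants: 25 methyl (2Z)-3-[(tert-butyldimethylsilyl)oxy]-2-{3-[(2R,3R)-3-[(2S,3S,4R)-3-formyl-5-oxo-4-{[(triisopropylsilyl)oxy]methyl}oxolan-2-yl]-2-methyloxiran-2-yl]propa-1,2-dien-1-yl}prop-2-enoate
Product: 27 methyl (1(10)E,2Z,4R,5R,6S,7R,8S,9S,11R)-9-[(tert-butyldimethylsilyl)oxy]-4,5-epoxy-8-hydroxy-13-[(triisopropylsilyl)oxy]germacra-1(10),2-dien-12,6-olid-14-oate, via macrocyclic allenoate 26 (not isolated)
Conditions: SmI2 (2.2 equiv), MeOH, THF (3 mM), −78 °C; then DBU, CH2Cl2, 0 °C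
Reagents that add atoms: none
Why: Proposed new method: SmI2 reduces the C8 aldehyde to a samarium ketyl that adds to C9, the β-carbon of the β-silyloxyacrylate, in a samarium-bridged closure (closest known types: SmI2-induced reductive cyclisation of aldehydes onto β-alkoxyacrylates and SmI2 ketyl–olefin medium-ring closures); the C10 radical is reduced to the trivalent-samarium allenyl enolate, protonated by MeOH to 26, and DBU then moves the C10 proton to C2 so that the allene becomes the conjugated diene. Only the ten-membered carbocycle is closed, in the 10-endo-trig mode, because the trans C4–C5 oxirane cannot sit in the six-, seven- or eight-membered rings that attack at C3, C2 or C1 would need. C8 and C9 are set together: the C7 stereocentre of the trans-lactone is expected to direct the ketyl face, and chelation of the ketyl oxygen to the ester carbonyl (held cis to the silyloxy group in the Z enol ether) with C7 anti to C10 places O8 and O9 syn, the 8S,9S arrangement. The step needs chemoselectivity for the aldehyde with the oxirane left intact; this is secured by the allene, whose second π-bond is orthogonal to the C10 radical and enolate so that neither spin nor charge reaches C3, and by the silyl ether, a poor β-leaving group on the enolate. C2=C3 should be Z because C2 is protonated on the outer face, anti to C4; C1=C10 should form with C9 and C2 cis, the tiglate-type geometry that is thermodynamically preferred and needs no second trans unit in the ring.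

Step 17
Reactants: 27 methyl (1(10)E,2Z,4R,5R,6S,7R,8S,9S,11R)-9-[(tert-butyldimethylsilyl)oxy]-4,5-epoxy-8-hydroxy-13-[(triisopropylsilyl)oxy]germacra-1(10),2-dien-12,6-olid-14-oate; 4 (2S,3R)-2,3-dimethyloxirane-2-carboxylic acid
Product: 29 methyl (1(10)E,2Z,4R,5R,6S,7S,8S,9S,11R)-9-[(tert-butyldimethylsilyl)oxy]-8-{[(2S,3R)-2,3-dimethyloxiran-2-yl]carbonyloxy}-4,5-epoxy-13-[(triisopropylsilyl)oxy]germacra-1(10),2-dien-12,6-olid-14-oate, via mixed anhydride 28 (not isolated)
Conditions: 2,4,6-Cl3C6H2COCl, Et3N, THF, 0 °C; then 27, DMAP, toluene, 23 °C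
Reagents that add atoms: none
Why: Yamaguchi esterification through the mixed anhydride acylates the only free hydroxyl (O8) with retention at C8 and leaves the quaternary glycidic acid centre intact.

Step 18
Reactants: 29 methyl (1(10)E,2Z,4R,5R,6S,7S,8S,9S,11R)-9-[(tert-butyldimethylsilyl)oxy]-8-{[(2S,3R)-2,3-dimethyloxiran-2-yl]carbonyloxy}-4,5-epoxy-13-[(triisopropylsilyl)oxy]germacra-1(10),2-dien-12,6-olid-14-oate
Product: 30 methyl (1(10)E,2Z,4R,5R,6S,7R,8S,9S,11R)-8-{[(2S,3R)-2,3-dimethyloxiran-2-yl]carbonyloxy}-4,5-epoxy-9,13-dihydroxygermacra-1(10),2-dien-12,6-olid-14-oate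
Conditions: Bu4NF, AcOH (1:1), THF, 0 → 23 °C
Reagents that add atoms: none
Why: Fluoride cleaves both silyl ethers; buffering with AcOH should suppress migration of the hindered acyl group from O8 to O9 and base-induced side reactions.

Step 19
Reactants: 30 methyl (1(10)E,2Z,4R,5R,6S,7R,8S,9S,11R)-8-{[(2S,3R)-2,3-dimethyloxiran-2-yl]carbonyloxy}-4,5-epoxy-9,13-dihydroxygermacra-1(10),2-dien-12,6-olid-14-oate
Product: 33 methyl (1(10)E,2Z,4R,5R,6S,7R,8S,9S)-9-acetoxy-8-{[(2S,3R)-2,3-dimethyloxiran-2-yl]carbonyloxy}-4,5-epoxygermacra-1(10),2,11(13)-trien-12,6-olid-14-oate (target), via primary mesylate 31 (not isolated), via 9-hydroxy α-methylene lactone 32 (not isolated)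
Conditions: MsCl, Et3N, CH2Cl2, −40 → 23 °C; then Ac2O, DMAP (cat.), 0 °C
Reagents that add atoms: acetic anhydride CC(=O)OC(C)=O
Why: The primary hydroxyl should be mesylated selectively, E1cB elimination of the β-mesyloxy lactone forms the exocyclic methylene, and the remaining hindered allylic C9 hydroxyl is then acetylated; no stereocentre is touched.

**Compound list**
1 | tiglic acid, (2E)-2-methylbut-2-enoic acid | C/C=C(\C)C(=O)O | starting material
2 | (2E)-2-methylbut-2-en-1-ol | C/C=C(\C)CO | intermediate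
3 | [(2R,3R)-2,3-dimethyloxiran-2-yl]methanol | OC[C@@]1(C)O[C@@H]1C | intermediate
4 | (2S,3R)-2,3-dimethyloxirane-2-carboxylic acid | OC(=O)[C@@]1(C)O[C@@H]1C | intermediate
5 | tert-butyldimethyl(prop-2-yn-1-yloxy)silane | C#CCO[Si](C)(C)C(C)(C)C | starting material
6 | dimethyl[(1E)-3-[(tert-butyldimethylsilyl)oxy]-2-methylprop-1-en-1-yl]alane | C[Al](C)/C=C(\C)CO[Si](C)(C)C(C)(C)C | intermediate
7 | lithium butyl(dimethyl)[(1E)-3-[(tert-butyldimethylsilyl)oxy]-2-methylprop-1-en-1-yl]aluminate | [Li+].CCCC[Al-](C)(C)/C=C(\C)CO[Si](C)(C)C(C)(C)C | intermediate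
8 | (2E)-4-[(tert-butyldimethylsilyl)oxy]-3-methylbut-2-en-1-ol | OC/C=C(\C)CO[Si](C)(C)C(C)(C)C | intermediate
9 | (2E)-4-[(tert-butyldimethylsilyl)oxy]-3-methylbut-2-enal | O=C/C=C(\C)CO[Si](C)(C)C(C)(C)C | intermediate
10 | methyl propiolate | C#CC(=O)OC | starting material
11 | methylzinc 3-methoxy-3-oxoprop-1-yn-1-ide | C[Zn]C#CC(=O)OC | intermediate
12 | methyl (4R,5E)-7-[(tert-butyldimethylsilyl)oxy]-4-hydroxy-6-methylhept-5-en-2-ynoate (6R in germacrane numbering) | O[C@H](/C=C(\C)CO[Si](C)(C)C(C)(C)C)C#CC(=O)OC | intermediate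
13 | methyl (4S)-4-hydroxy-4-[(2R,3R)-3-{[(tert-butyldimethylsilyl)oxy]methyl}-3-methyloxiran-2-yl]but-2-ynoate (4R,5R,6S) | O[C@H]([C@H]1O[C@]1(C)CO[Si](C)(C)C(C)(C)C)C#CC(=O)OC | intermediate
14 | methyl (2Z,4S)-4-hydroxy-4-[(2R,3R)-3-{[(tert-butyldimethylsilyl)oxy]methyl}-3-methyloxiran-2-yl]but-2-enoate | O[C@H]([C@H]1O[C@]1(C)CO[Si](C)(C)C(C)(C)C)/C=C\C(=O)OC | intermediate
15 | (5S)-5-[(2R,3R)-3-{[(tert-butyldimethylsilyl)oxy]methyl}-3-methyloxiran-2-yl]furan-2(5H)-one | O=C1O[C@H]([C@H]2O[C@]2(C)CO[Si](C)(C)C(C)(C)C)C=C1 | intermediate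
16 | bromomagnesium enolate of the 7-vinyl lactone (vinyl anti to the C6 side chain) | Br[Mg]OC1=C[C@H](C=C)[C@@H]([C@H]2O[C@]2(C)CO[Si](C)(C)C(C)(C)C)O1 | intermediate
17 | (3R,4S,5S)-5-[(2R,3R)-3-{[(tert-butyldimethylsilyl)oxy]methyl}-3-methyloxiran-2-yl]-4-ethenyl-3-{[(triisopropylsilyl)oxy]methyl}oxolan-2-one (4R,5R,6S,7S,11R; all-trans lactone) | O=C1O[C@H]([C@H]2O[C@]2(C)CO[Si](C)(C)C(C)(C)C)[C@@H](C=C)[C@@H]1CO[Si](C(C)C)(C(C)C)C(C)C | intermediate
18 | (3R,4S,5S)-4-ethenyl-5-[(2R,3R)-3-(hydroxymethyl)-3-methyloxiran-2-yl]-3-{[(triisopropylsilyl)oxy]methyl}oxolan-2-one | O=C1O[C@H]([C@H]2O[C@]2(C)CO)[C@@H](C=C)[C@@H]1CO[Si](C(C)C)(C(C)C)C(C)C | intermediate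
19 | (2S,3R)-3-[(2S,3S,4R)-3-ethenyl-5-oxo-4-{[(triisopropylsilyl)oxy]methyl}oxolan-2-yl]-2-methyloxirane-2-carbaldehyde | O=C1O[C@H]([C@H]2O[C@]2(C)C=O)[C@@H](C=C)[C@@H]1CO[Si](C(C)C)(C(C)C)C(C)C | intermediate
20 | (3R,4S,5S)-4-ethenyl-5-[(2R,3R)-3-(1-hydroxyprop-2-yn-1-yl)-3-methyloxiran-2-yl]-3-{[(triisopropylsilyl)oxy]methyl}oxolan-2-one (C3 epimers) | O=C1O[C@H]([C@H]2O[C@]2(C)C(O)C#C)[C@@H](C=C)[C@@H]1CO[Si](C(C)C)(C(C)C)C(C)C | intermediate
21 | 8,8a-diol from osmylation of the vinyl group of 20 (C3 and C8 epimers) | O=C1O[C@H]([C@H]2O[C@]2(C)C(O)C#C)[C@@H](C(O)CO)[C@@H]1CO[Si](C(C)C)(C(C)C)C(C)C | intermediate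
22 | (2S,3S,4R)-2-[(2R,3R)-3-(1-hydroxyprop-2-yn-1-yl)-3-methyloxiran-2-yl]-5-oxo-4-{[(triisopropylsilyl)oxy]methyl}oxolane-3-carbaldehyde (C3 epimers) | O=C1O[C@H]([C@H]2O[C@]2(C)C(O)C#C)[C@@H](C=O)[C@@H]1CO[Si](C(C)C)(C(C)C)C(C)C | intermediate
23 | methyl (2E)-3-({1-[(2R,3R)-3-[(2S,3S,4R)-3-formyl-5-oxo-4-{[(triisopropylsilyl)oxy]methyl}oxolan-2-yl]-2-methyloxiran-2-yl]prop-2-yn-1-yl}oxy)prop-2-enoate (C3 epimers) | O=C1O[C@H]([C@H]2O[C@]2(C)C(O/C=C/C(=O)OC)C#C)[C@@H](C=O)[C@@H]1CO[Si](C(C)C)(C(C)C)C(C)C | intermediate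
24 | methyl 2-formyl-5-[(2R,3R)-3-[(2S,3S,4R)-3-formyl-5-oxo-4-{[(triisopropylsilyl)oxy]methyl}oxolan-2-yl]-2-methyloxiran-2-yl]penta-3,4-dienoate (C10 and allene-axis epimers, enolised) | O=C1O[C@H]([C@H]2O[C@]2(C)C=C=CC(C=O)C(=O)OC)[C@@H](C=O)[C@@H]1CO[Si](C(C)C)(C(C)C)C(C)C | intermediate
25 | methyl (2Z)-3-[(tert-butyldimethylsilyl)oxy]-2-{3-[(2R,3R)-3-[(2S,3S,4R)-3-formyl-5-oxo-4-{[(triisopropylsilyl)oxy]methyl}oxolan-2-yl]-2-methyloxiran-2-yl]propa-1,2-dien-1-yl}prop-2-enoate (allene-axis epimers) | O=C1O[C@H]([C@H]2O[C@]2(C)C=C=C/C(C(=O)OC)=C/O[Si](C)(C)C(C)(C)C)[C@@H](C=O)[C@@H]1CO[Si](C(C)C)(C(C)C)C(C)C | intermediate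
26 | methyl (4R,5R,6S,7R,8S,9S,11R)-9-[(tert-butyldimethylsilyl)oxy]-4,5-epoxy-8-hydroxy-13-[(triisopropylsilyl)oxy]germacra-1,2-dien-12,6-olid-14-oate (C10 and allene-axis epimers) | CC(C)[Si](C(C)C)(C(C)C)OC[C@@H]1C(=O)O[C@H]2[C@H]1[C@H](O)[C@@H](O[Si](C)(C)C(C)(C)C)C(C(=O)OC)C=C=C[C@@]1(C)O[C@H]21 | intermediate
27 | methyl (1(10)E,2Z,4R,5R,6S,7R,8S,9S,11R)-9-[(tert-butyldimethylsilyl)oxy]-4,5-epoxy-8-hydroxy-13-[(triisopropylsilyl)oxy]germacra-1(10),2-dien-12,6-olid-14-oate | CC(C)[Si](C(C)C)(C(C)C)OC[C@@H]1C(=O)O[C@H]2[C@H]1[C@H](O)[C@@H](O[Si](C)(C)C(C)(C)C)/C(C(=O)OC)=C\C=C/[C@@]1(C)O[C@H]21 | intermediate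
28 | (2S,3R)-2,3-dimethyloxirane-2-carboxylic 2,4,6-trichlorobenzoic anhydride | O=C(OC(=O)c1c(Cl)cc(Cl)cc1Cl)[C@@]1(C)O[C@@H]1C | intermediate
29 | methyl (1(10)E,2Z,4R,5R,6S,7S,8S,9S,11R)-9-[(tert-butyldimethylsilyl)oxy]-8-{[(2S,3R)-2,3-dimethyloxiran-2-yl]carbonyloxy}-4,5-epoxy-13-[(triisopropylsilyl)oxy]germacra-1(10),2-dien-12,6-olid-14-oate | CC(C)[Si](C(C)C)(C(C)C)OC[C@@H]1C(=O)O[C@H]2[C@H]1[C@H](OC(=O)[C@@]1(C)O[C@@H]1C)[C@@H](O[Si](C)(C)C(C)(C)C)/C(C(=O)OC)=C\C=C/[C@@]1(C)O[C@H]21 | intermediate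
30 | methyl (1(10)E,2Z,4R,5R,6S,7R,8S,9S,11R)-8-{[(2S,3R)-2,3-dimethyloxiran-2-yl]carbonyloxy}-4,5-epoxy-9,13-dihydroxygermacra-1(10),2-dien-12,6-olid-14-oate | OC[C@@H]1C(=O)O[C@H]2[C@H]1[C@H](OC(=O)[C@@]1(C)O[C@@H]1C)[C@@H](O)/C(C(=O)OC)=C\C=C/[C@@]1(C)O[C@H]21 | intermediate
31 | 13-O-methanesulfonate of 30 | CS(=O)(=O)OC[C@@H]1C(=O)O[C@H]2[C@H]1[C@H](OC(=O)[C@@]1(C)O[C@@H]1C)[C@@H](O)/C(C(=O)OC)=C\C=C/[C@@]1(C)O[C@H]21 | intermediate
32 | methyl (1(10)E,2Z,4R,5R,6S,7R,8S,9S)-8-{[(2S,3R)-2,3-dimethyloxiran-2-yl]carbonyloxy}-4,5-epoxy-9-hydroxygermacra-1(10),2,11(13)-trien-12,6-olid-14-oate | C=C1C(=O)O[C@H]2[C@H]1[C@H](OC(=O)[C@@]1(C)O[C@@H]1C)[C@@H](O)/C(C(=O)OC)=C\C=C/[C@@]1(C)O[C@H]21 | intermediate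
33 | methyl (1(10)E,2Z,4R,5R,6S,7R,8S,9S)-9-acetoxy-8-{[(2S,3R)-2,3-dimethyloxiran-2-yl]carbonyloxy}-4,5-epoxygermacra-1(10),2,11(13)-trien-12,6-olid-14-oate (CNP0229507.7) | C=C1C(=O)O[C@H]2[C@H]1[C@H](OC(=O)[C@@]1(C)O[C@@H]1C)[C@@H](OC(C)=O)/C(C(=O)OC)=C\C=C/[C@@]1(C)O[C@H]21 | target

**Totals**
Total step count: 19. Longest linear sequence: 16 steps (5 → 33, steps 4–19); the side-chain acid 4 takes 3 steps.

**Steps most likely to fail**

1. Step 16 (Proposed new method). The ten-membered closure may be slower than further reduction and protonation of the ketyl (giving the C8 carbinol) or than pinacol dimerisation, and the facial selectivity at C8 may be poor. Fallback with known reaction types: set out from 25 and form the ring through the C8 acyl radical instead of the ketyl. Photocatalytic hydrogen-atom-transfer hydroacylation of electron-poor alkenes by aldehydes and endo acyl-radical macrocyclisations onto acrylates are both known, and an acyl radical cannot be over-reduced. Irradiation at 390 nm with (Bu4N)4W10O32 (2 mol %) in MeCN should give the macrocyclic 8-oxo allenoate F1. DBU in CH2Cl2 at 0 °C should then give the 8-oxo dienoate F2. Felkin–Anh reduction with LiBH(s-Bu)3 in THF at −78 °C, with the bulky non-chelating C9 silyloxy group anti to the hydride, should give the syn carbinol, so the route comes back at 27 with C8 set in a separate step.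

2. Step 7. Facial selectivity of the directed epoxidation may be poor, because the slim alkynyl group can compete with H-6 for the in-plane position and erode the threo preference. Fallback: set the oxirane first under reagent control. From 8, Sharpless asymmetric epoxidation (Ti(OiPr)4, D-(−)-diethyl tartrate, t-BuOOH) should give the epoxy alcohol F3. Dess–Martin oxidation gives the epoxy aldehyde F4. Zinc–ProPhenol alkynylation of F4 with 10 (reagent control at C6, helped by zinc chelation to the oxirane oxygen) comes back at 13.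

3. Step 9. The hindered magnesium enolate may be protonated, O-alkylated or left unreacted by the chloromethyl ether. Fallback: replace the alkylation by an aldol. From 15, copper-catalysed vinyl Grignard addition with an aqueous quench gives the vinyl lactone F5. LDA and monomeric formaldehyde at −78 °C (aldol anti to the vinyl group) give the hydroxymethyl lactone F6. Silylation with i-Pr3SiCl and imidazole comes back at 17.

Further compounds
F1 | step 16 | methyl (4R,5R,6S,7S,9S,11R)-9-[(tert-butyldimethylsilyl)oxy]-4,5-epoxy-8-oxo-13-[(triisopropylsilyl)oxy]germacra-1,2-dien-12,6-olid-14-oate (C10 and allene-axis epimers) | CC(C)[Si](C(C)C)(C(C)C)OC[C@@H]1C(=O)O[C@H]2[C@H]1C(=O)[C@@H](O[Si](C)(C)C(C)(C)C)C(C(=O)OC)C=C=C[C@@]1(C)O[C@H]21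
F2 | step 16 | methyl (1(10)E,2Z,4R,5R,6S,7S,9S,11R)-9-[(tert-butyldimethylsilyl)oxy]-4,5-epoxy-8-oxo-13-[(triisopropylsilyl)oxy]germacra-1(10),2-dien-12,6-olid-14-oate | CC(C)[Si](C(C)C)(C(C)C)OC[C@@H]1C(=O)O[C@H]2[C@H]1C(=O)[C@@H](O[Si](C)(C)C(C)(C)C)/C(C(=O)OC)=C\C=C/[C@@]1(C)O[C@H]21
F3 | step 7 | [(2R,3R)-3-{[(tert-butyldimethylsilyl)oxy]methyl}-3-methyloxiran-2-yl]methanol | OC[C@H]1O[C@]1(C)CO[Si](C)(C)C(C)(C)C
F4 | step 7 | (2S,3R)-3-{[(tert-butyldimethylsilyl)oxy]methyl}-3-methyloxirane-2-carbaldehyde | O=C[C@H]1O[C@]1(C)CO[Si](C)(C)C(C)(C)C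
F5 | step 9 | (4R,5S)-5-[(2R,3R)-3-{[(tert-butyldimethylsilyl)oxy]methyl}-3-methyloxiran-2-yl]-4-ethenyloxolan-2-one | O=C1O[C@H]([C@H]2O[C@]2(C)CO[Si](C)(C)C(C)(C)C)[C@@H](C=C)C1
F6 | step 9 | (3R,4S,5S)-5-[(2R,3R)-3-{[(tert-butyldimethylsilyl)oxy]methyl}-3-methyloxiran-2-yl]-4-ethenyl-3-(hydroxymethyl)oxolan-2-one | O=C1O[C@H]([C@H]2O[C@]2(C)CO[Si](C)(C)C(C)(C)C)[C@@H](C=C)[C@@H]1CO
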